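**Strategy.** The angular C20 methyl is traced back to a cyclopropane spanning C1–C10 of ring A, made by hydroxyl-directed Simmons–Smith cyclopropanation and later cut open at C1–C20 through the C2 ketone. The step exploits the allylic 2β-hydroxyl on ring A, which sits syn to the axial C19 ester at C4 and steers CH2 onto the hindered β face of the C1=C10 alkene, creating C10 and C1 in one operation. The precursor is a bicyclic 2β-hydroxy-Δ1(10),5-diene with C9 as a dioxolane and C19 as a fluoride-labile 2-(trimethylsilyl)ethyl ester, built from 3,5-dimethoxybenzoic acid by Birch methylation, Stork–Danheiser annulation and CBS reduction.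

Key step: step 13

Remark (numbering): labdane numbering is used for all intermediates, monocyclic ones included; TMSE = 2-(trimethylsilyl)ethyl; C18 = 4-CH3, C19 = 4-carboxyl.
Remark (assumption): which menthyl enol ether from step 4 is the (4S)-isomer is to be assigned by X-ray analysis or chemical correlation. C5 in 10 and 13–18, C10 in 13 and C2 in 15 and 16 are left open because these centres are erased later.

Step 1
Reactants: 1 3,5-dimethoxybenzoic acid
Product: 3 3,5-dimethoxy-1-methylcyclohexa-2,5-diene-1-carboxylic acid, via dilithium enediolate 2 (not isolated)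
Conditions: Li, NH3(l)/THF, −78 °C; then MeI, −78 °C to rt; cold aq. HCl to pH 5
Reagents that add atoms: iodomethane, CI
Why: Birch reduction places the two electrons at the ipso and para carbons and the resulting carboxylate enolate is C-methylated at the ipso carbon (Birch reductive alkylation), both methoxy groups remaining as enol ethers.

Step 2
Reactants: 3 3,5-dimethoxy-1-methylcyclohexa-2,5-diene-1-carboxylic acid
Product: 4 TMSE 3,5-dimethoxy-1-methylcyclohexa-2,5-diene-1-carboxylate
Conditions: Me3SiCH2CH2OH, PPh3, DIAD, THF, 0 °C to rt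
Reagents that add atoms: 2-(trimethylsilyl)ethanol, C[Si](C)(C)CCO
Why: In a Mitsunobu esterification the hindered tertiary acid acts as the nucleophile at an unhindered primary carbon, so the ester should form under neutral conditions that spare the enol ethers.

Step 3
Reactants: 4 TMSE 3,5-dimethoxy-1-methylcyclohexa-2,5-diene-1-carboxylate
Product: 5 TMSE 1-methyl-3,5-dioxocyclohexane-1-carboxylate (symmetrical dione, mainly enol)
Conditions: 1 M HCl, THF, rt
Reagents that add atoms: water, O
Why: Acid hydrolysis of both enol ethers should give the achiral 1,3-dione, the silylethyl ester tolerating dilute aqueous acid and the γ-carboxyl being unable to decarboxylate.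

Step 4
Reactants: 5 TMSE 1-methyl-3,5-dioxocyclohexane-1-carboxylate; 6 (1R,2S,5R)-(−)-menthol
Product: 7 TMSE (1S)-1-methyl-3-[(1R,2S,5R)-menthyloxy]-5-oxocyclohex-3-ene-1-carboxylate (C4 S in labdane numbering)
Conditions: TsOH (cat.), benzene, reflux, Dean–Stark; separation of the two C4 diastereomers by chromatography or crystallisation
Reagents that add atoms: none
Why: Acid-catalysed enol etherification of the dione with a chiral alcohol gives two vinylogous esters differing only at the quaternary carbon, which as diastereomers should be separable, so that C4 is fixed by auxiliary-based resolution, while the unwanted (1R)-isomer can be hydrolysed back to 5 under the conditions of step 3 and used again.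

Step 5
Reactants: 7 (4S)-menthyl vinylogous ester; 8 1-bromo-3-chloropropane
Product: 10 TMSE (1S)-6-(3-chloropropyl)-1-methyl-3-(menthyloxy)-5-oxocyclohex-3-ene-1-carboxylate (chain on C5; C5 epimers), via lithium enolate 9 (not isolated)
Conditions: LDA, THF, −78 °C; then 8, DMPU, −78 to 0 °C
Reagents that add atoms: none
Why: In this Stork–Danheiser alkylation kinetic deprotonation occurs at the α′-CH2 (future C5) and the enolate displaces bromide in preference to chloride, the new C5 centre being irrelevant because it is erased in step 11.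

Step 6
Reactants: 10 alkylated vinylogous ester; 11 1,3-dithiane
Product: 14 TMSE (1S)-2-(3-chloropropyl)-3-(1,3-dithian-2-yl)-1-methyl-5-oxocyclohex-3-ene-1-carboxylate (C2 ketone; Δ1(10); dithianyl on C10; C5 epimers), via 2-lithio-1,3-dithiane 12 (not isolated), via lithium alkoxide adduct 13 (not isolated)
Conditions: 11, n-BuLi, THF, −30 °C; then 10, −78 °C; then 2 M HCl, THF, rt
Reagents that add atoms: water, O
Why: Corey–Seebach acyl-anion addition to the vinylogous ester carbonyl (future C10), followed by acid-induced loss of water and of the menthyl enol ether, should give the transposed enone (second half of the Stork–Danheiser sequence) and return the auxiliary.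

Step 7
Reactants: 14 dithianyl enone
Product: 15 TMSE (1S)-2-(3-chloropropyl)-3-(1,3-dithian-2-yl)-5-hydroxy-1-methylcyclohex-3-ene-1-carboxylate (C2 and C5 epimers)
Conditions: NaBH4, CeCl3·7H2O, MeOH, −20 °C
Reagents that add atoms: none
Why: Luche 1,2-reduction removes the enone so that ring closure proceeds through a sulfur-stabilised allyl anion and not through a dienolate that could alkylate at C1, the carbinol configuration being irrelevant because it is re-oxidised in step 9.

Step 8
Reactants: 15 allylic alcohol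
Product: 16 bicyclic allylic alcohol: TMSE (4S)-2-hydroxy-Δ1(10)-octalin-19-oate with C9 as spiro-1,3-dithiane (C2 and C5 epimers)
Conditions: LDA (2.5 equiv), THF/DMPU, −78 to 0 °C
Reagents that add atoms: none
Why: After O-deprotonation the 2-alkenyl-1,3-dithiane is deprotonated at C9 and alkylated at the sulfur-bearing carbon by the tethered chloride (6-exo-tet Corey–Seebach alkylation), closing ring B, while the alkoxide, unlike an ether, cannot be expelled by 1,4-elimination.

Step 9
Reactants: 16 bicyclic allylic alcohol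
Product: 17 bicyclic enone: TMSE (4S)-2-oxo-Δ1(10)-octalin-19-oate with C9 as spiro-1,3-dithiane (C5 epimers)
Conditions: MnO2, CH2Cl2, rt
Reagents that add atoms: none
Why: Manganese dioxide oxidises allylic alcohols selectively and should leave the thioketal and the ester untouched.

Step 10
Reactants: 17 dithiane enone
Product: 18 TMSE (4S)-2-oxo-Δ1(10)-octalin-19-oate with C9 as 1,3-dioxolane (C5 epimers)
Conditions: PhI(OCOCF3)2, HOCH2CH2OH, MeCN, 0 °C to rt
Reagents that add atoms: ethylene glycol, OCCO
Why: Iodine(III) activation of sulfur in the presence of the diol should convert the thioketal directly into the dioxolane (oxidative trans-ketalisation), so that neither a free C9 ketone (an ene-dione) nor sulfur reaches the borane, zinc and rhodium steps.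

Step 11
Reactants: 18 dioxolane enone
Product: 19 TMSE (4S)-2-oxo-Δ1(10),5-octadien-19-oate with C9 dioxolane (linear dienone)
Conditions: chloranil, t-BuOH, reflux
Reagents that add atoms: none
Why: Quinone dehydrogenation through the extended dienol removes hydride from C6 and should give the linear dienone (as for steroidal 4-en-3-ones to 4,6-dien-3-ones), the quaternary C4 excluding a cross-conjugated isomer and both C5 epimers converging.

Step 12
Reactants: 19 dienone
Product: 20 TMSE (2R,4S)-2β-hydroxy-Δ1(10),5-diene-19-oate with C9 dioxolane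
Conditions: (S)-Me-CBS (20 mol%), catecholborane, toluene, −78 °C
Reagents that add atoms: none
Why: In the CBS reduction the oxazaborolidine treats the enone carbon as the large group and delivers hydride to the α (Si) face, which is also anti to the pseudo-axial C19 ester, so catalyst and substrate should reinforce each other to give the 2β-alcohol.

Step 13
Reactants: 20 2β-hydroxy-Δ1(10),5-diene
Product: 21 TMSE 2β-hydroxy-1β,10β-methylene-Δ5-ene-19-oate with C9 dioxolane (cyclopropane C1–C10–C20 on the β face)
Conditions: Et2Zn, CH2I2, CH2Cl2, −15 to 0 °C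
Reagents that add atoms: diiodomethane, ICI
Why: Diethylzinc deprotonates the hydroxyl and the zinc alkoxide binds ethyl(iodomethyl)zinc, which transfers CH2 to the adjacent C1=C10 alkene through a concerted butterfly transition state (hydroxyl-directed Simmons–Smith cyclopropanation, Furukawa variant), the closest precedent being syn cyclopropanation of cyclohex-2-enols. The ring C1–C10–C20 closes in one concerted [2+1] methylene transfer in which C10–C20 and C1–C20 form on the same face. Both new centres are set by the 2β-carbinol, since the bound carbenoid can only reach the β face, so C20 is β on C10 and H1 is α. The step needs site selectivity for C1=C10 over C5=C6 and β-face selectivity against the steric bias of the axial C19 ester; both follow from coordination, because C5=C6 is out of reach of the alkoxide-bound carbenoid and directed delivery overrides sterics. Low temperature and a non-coordinating solvent should keep zinc iodide from ionising the doubly allylic carbinol or promoting lactonisation onto C19.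

Step 14
Reactants: 21 cyclopropyl carbinol
Product: 22 TMSE 2β-hydroxy-1β,10β-methylene-5α-H-19-oate with C9 dioxolane
Conditions: H2 (3 atm), 5% Rh/Al2O3, EtOAc, rt
Reagents that add atoms: none
Why: Heterogeneous hydrogenation from the α face, which carries only the C18 methyl while the β face is blocked by the cyclopropane CH2 and the C19 ester, should set 5α-H (the future trans ring fusion), rhodium being far less prone than palladium to hydrogenolyse an alkenyl cyclopropane.

Step 15
Reactants: 22 saturated cyclopropyl carbinol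
Product: 23 TMSE 2-oxo-1β,10β-methylene-5α-H-19-oate with C9 dioxolane
Conditions: Dess–Martin periodinane, NaHCO3, CH2Cl2, rt
Reagents that add atoms: none
Why: Dess–Martin oxidation of the secondary carbinol gives the cyclopropyl ketone under buffered conditions that avoid cyclopropylcarbinyl cation rearrangement.

Step 16
Reactants: 23 cyclopropyl ketone
Product: 24 TMSE 10β-methyl-2-oxo-5α-decalin-19-oate with C9 dioxolane
Conditions: SmI2, DMPU, t-BuOH, THF, −78 °C to rt
Reagents that add atoms: none
Why: The ketyl cleaves the cyclopropane bond best aligned with the carbonyl π system, the exocyclic C1–C20 bond, and the primary radical is reduced and protonated to the C20 methyl (reductive cleavage of a cyclopropyl ketone), samarium diiodide being chosen over lithium–ammonia because it spares the ester.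

Step 17
Reactants: 24 2-ketone
Product: 26 TMSE 2α-hydroxy-10β-methyl-9-oxo-5α-decalin-19-oate, via 2α-hydroxy 9-dioxolane 25 (not isolated)
Conditions: SmI2, THF/H2O, 0 °C; then 2 M HCl, THF, 40 °C
Reagents that add atoms: water, O
Why: Electron-transfer reduction of the C2 ketone is thermodynamically controlled and should place the hydroxyl equatorial (2α), away from the syn-axial C20 methyl and C19 ester that would steer hydride reagents to the 2β-alcohol, after which aqueous acid hydrolyses the C9 dioxolane.

Step 18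
Reactants: 26 hydroxy ketone
Product: 27 TMSE 2α-(tert-butyldimethylsilyloxy)-10β-methyl-9-oxo-5α-decalin-19-oate
Conditions: TBSCl, imidazole, DMF, rt
Reagents that add atoms: tert-butyldimethylsilyl chloride, CC(C)(C)[Si](C)(C)Cl
Why: Standard silylation of the unhindered equatorial alcohol protects it for the enolisation, borane and ylide steps.

Step 19
Reactants: 27 silyl ether ketone
Product: 29 C9 enol triflate of 27 (C8=C9; 2α-OTBS; 19-TMSE ester), via potassium enolate 28 (not isolated)
Conditions: KHMDS, THF, −78 °C; then PhNTf2, −78 to 0 °C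
Reagents that add atoms: N-phenylbis(trifluoromethanesulfonimide), O=S(=O)(N(c1ccccc1)S(=O)(=O)C(F)(F)F)C(F)(F)F
Why: The C9 ketone can enolise only towards C8 because C10 is quaternary, and O-sulfonylation of the potassium enolate should give a single enol triflate.

Step 20
Reactants: 29 enol triflate; 30 2-methyl-2-vinyl-1,3-dioxolane
Product: 32 Δ8(9)-ene carrying the C11–C13 chain at C9 with C13 as dioxolane (2α-OTBS; 19-TMSE ester), via B-alkyl-9-BBN 31 (not isolated)
Conditions: 30, 9-BBN, THF, rt; then 29, Pd(dppf)Cl2, AsPh3, Cs2CO3, DMF/H2O, rt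
Reagents that add atoms: none
Why: In this B-alkyl Suzuki–Miyaura coupling 9-BBN adds to the terminal carbon of the vinyl dioxolane and the primary alkyl group is transferred to the enol triflate, forming C9–C11.

Step 21
Reactants: 32 Δ8(9)-ene
Product: 34 secondary 8α-alcohol (9α-H; side chain 9β; C13 dioxolane), via C8 alkylborane 33 (not isolated)
Conditions: BH3·THF, THF, 0 °C to rt; then NaOH, H2O2, 0 °C
Reagents that add atoms: hydrogen peroxide, OO
Why: Hydroboration places boron on C8 and hydrogen on C9 by syn addition from the α face, opposite the axial C20 methyl, which sets 9α-H with the side chain equatorial, and oxidation proceeds with retention.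

Step 22
Reactants: 34 8α-alcohol
Product: 35 C8 ketone (9β side chain; C13 dioxolane)
Conditions: Dess–Martin periodinane, NaHCO3, CH2Cl2, rt
Reagents that add atoms: none
Why: Dess–Martin oxidation gives the C8 ketone, and although C9 becomes epimerisable the equatorial 9β side chain already present is the thermodynamically preferred arrangement.

Step 23
Reactants: 35 C8 ketone
Product: 36 exocyclic 8(17)-alkene (C13 dioxolane; 2α-OTBS; 19-TMSE ester)
Conditions: Ph3PCH3Br, KOtBu, toluene, 80 °C
Reagents that add atoms: methyltriphenylphosphonium bromide, [Br-].C[P+](c1ccccc1)(c1ccccc1)c1ccccc1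
Why: Wittig methylenation of a C8 ketone is the standard entry to the 8(17)-alkene of labdanes, and the non-stabilised ylide should not attack the hindered ester.

Step 24
Reactants: 36 side-chain dioxolane
Product: 37 methyl ketone: TMSE 2α-(tert-butyldimethylsilyloxy)-13-oxo-14,15-dinorlabd-8(17)-en-19-oate
Conditions: PPTS, acetone/H2O, 50 °C
Reagents that add atoms: water, O
Why: Mild acid-catalysed ketal hydrolysis should free the methyl ketone without migration of the exocyclic alkene or loss of either silyl group.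

Step 25
Reactants: 37 methyl ketone
Product: 38 protected diester: 15-methyl 19-TMSE (13E)-2α-(tert-butyldimethylsilyloxy)labda-8(17),13-diene-15,19-dioate
Conditions: (MeO)2P(O)CH2CO2Me, NaH, THF, 0 °C to reflux
Reagents that add atoms: trimethyl phosphonoacetate, COC(=O)CP(=O)(OC)OC
Why: Horner–Wadsworth–Emmons olefination of the methyl ketone is biased towards the (E)-enoate (chain trans to the ester), and the minor (Z)-isomer is to be removed by chromatography.

Step 26
Reactants: 38 protected diester
Product: 40 Hypoxyterpoid A, via 19-acid 15-methyl ester 39 (not isolated)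
Conditions: TBAF, THF, rt; then LiOH, H2O/MeOH, 40 °C; then 1 M HCl to pH 3
Reagents that add atoms: lithium hydroxide, [Li+].[OH-]
Why: Fluoride attacks silicon to release the C2 hydroxyl and, by loss of ethylene, the hindered C19 carboxylate without attack at the neopentyl carbonyl, and hydroxide then saponifies the unhindered conjugated methyl ester (fluoride-induced silyl cleavage, then ester hydrolysis).

**Compound list**

1 | 3,5-dimethoxybenzoic acid | COc1cc(OC)cc(c1)C(=O)O | starting material
2 | dilithium enediolate of 1,4-dihydro-3,5-dimethoxybenzoic acid | [Li+].[Li+].[O-]C([O-])=C1C=C(OC)CC(OC)=C1 | intermediate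
3 | 3,5-dimethoxy-1-methylcyclohexa-2,5-diene-1-carboxylic acid | COC1=CC(C)(C(=O)O)C=C(OC)C1 | intermediate
4 | TMSE 3,5-dimethoxy-1-methylcyclohexa-2,5-diene-1-carboxylate | COC1=CC(C)(C(=O)OCC[Si](C)(C)C)C=C(OC)C1 | intermediate
5 | TMSE 1-methyl-3,5-dioxocyclohexane-1-carboxylate | O=C1CC(=O)CC(C)(C(=O)OCC[Si](C)(C)C)C1 | intermediate
6 | (1R,2S,5R)-(−)-menthol | CC(C)[C@@H]1CC[C@@H](C)C[C@H]1O | starting material
7 | TMSE (1S)-1-methyl-3-[(1R,2S,5R)-menthyloxy]-5-oxocyclohex-3-ene-1-carboxylate | O=C1C=C(O[C@@H]2C[C@H](C)CC[C@H]2C(C)C)C[C@](C)(C(=O)OCC[Si](C)(C)C)C1 | intermediate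
8 | 1-bromo-3-chloropropane | ClCCCBr | starting material
9 | lithium α′-enolate of 7 | [Li+].[O-]C1=C[C@@](C)(C(=O)OCC[Si](C)(C)C)CC(O[C@@H]2C[C@H](C)CC[C@H]2C(C)C)=C1 | intermediate
10 | TMSE (1S)-6-(3-chloropropyl)-1-methyl-3-(menthyloxy)-5-oxocyclohex-3-ene-1-carboxylate (C5 epimers) | ClCCCC1C(=O)C=C(O[C@@H]2C[C@H](C)CC[C@H]2C(C)C)C[C@]1(C)C(=O)OCC[Si](C)(C)C | intermediate
11 | 1,3-dithiane | C1CSCSC1 | starting material
12 | 2-lithio-1,3-dithiane | [Li]C1SCCCS1 | intermediate
13 | lithium alkoxide of the 1,2-adduct of 12 to 10 | [Li+].[O-]C1(C2SCCCS2)C=C(O[C@@H]2C[C@H](C)CC[C@H]2C(C)C)C[C@](C)(C(=O)OCC[Si](C)(C)C)C1CCCCl | intermediate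
14 | TMSE (1S)-2-(3-chloropropyl)-3-(1,3-dithian-2-yl)-1-methyl-5-oxocyclohex-3-ene-1-carboxylate (C5 epimers) | ClCCCC1C(C2SCCCS2)=CC(=O)C[C@]1(C)C(=O)OCC[Si](C)(C)C | intermediate
15 | TMSE (1S)-2-(3-chloropropyl)-3-(1,3-dithian-2-yl)-5-hydroxy-1-methylcyclohex-3-ene-1-carboxylate (C2, C5 epimers) | ClCCCC1C(C2SCCCS2)=CC(O)C[C@]1(C)C(=O)OCC[Si](C)(C)C | intermediate
16 | TMSE (4S)-2-hydroxy-Δ1(10)-octalin-19-oate, C9 spiro-1,3-dithiane (C2, C5 epimers) | C1CCC2C(=CC(O)C[C@]2(C)C(=O)OCC[Si](C)(C)C)C13SCCCS3 | intermediate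
17 | TMSE (4S)-2-oxo-Δ1(10)-octalin-19-oate, C9 spiro-1,3-dithiane (C5 epimers) | C1CCC2C(=CC(=O)C[C@]2(C)C(=O)OCC[Si](C)(C)C)C13SCCCS3 | intermediate
18 | TMSE (4S)-2-oxo-Δ1(10)-octalin-19-oate, C9 dioxolane (C5 epimers) | C1CCC2C(=CC(=O)C[C@]2(C)C(=O)OCC[Si](C)(C)C)C13OCCO3 | intermediate
19 | TMSE (4S)-2-oxo-Δ1(10),5-diene-19-oate, C9 dioxolane | C1CC=C2C(=CC(=O)C[C@]2(C)C(=O)OCC[Si](C)(C)C)C13OCCO3 | intermediate
20 | TMSE (2R,4S)-2β-hydroxy-Δ1(10),5-diene-19-oate, C9 dioxolane (key-step precursor) | C1CC=C2C(=C[C@H](O)C[C@]2(C)C(=O)OCC[Si](C)(C)C)C13OCCO3 | intermediate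
21 | TMSE 2β-hydroxy-1β,10β-methylene-Δ5-ene-19-oate, C9 dioxolane (key-step product) | C1CC=C2[C@@]3(C[C@@H]3[C@H](O)C[C@]2(C)C(=O)OCC[Si](C)(C)C)C14OCCO4 | intermediate
22 | TMSE 2β-hydroxy-1β,10β-methylene-5α-H-19-oate, C9 dioxolane | C1CC[C@@H]2[C@@]3(C[C@@H]3[C@H](O)C[C@]2(C)C(=O)OCC[Si](C)(C)C)C14OCCO4 | intermediate
23 | TMSE 2-oxo-1β,10β-methylene-5α-H-19-oate, C9 dioxolane | C1CC[C@@H]2[C@@]3(C[C@@H]3C(=O)C[C@]2(C)C(=O)OCC[Si](C)(C)C)C14OCCO4 | intermediate
24 | TMSE 10β-methyl-2-oxo-5α-decalin-19-oate, C9 dioxolane | C1CC[C@@H]2[C@](C)(CC(=O)C[C@]2(C)C(=O)OCC[Si](C)(C)C)C13OCCO3 | intermediate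
25 | TMSE 2α-hydroxy-10β-methyl-5α-decalin-19-oate, C9 dioxolane | C1CC[C@@H]2[C@](C)(C[C@@H](O)C[C@]2(C)C(=O)OCC[Si](C)(C)C)C13OCCO3 | intermediate
26 | TMSE 2α-hydroxy-10β-methyl-9-oxo-5α-decalin-19-oate | C1CC[C@@H]2[C@](C)(C[C@@H](O)C[C@]2(C)C(=O)OCC[Si](C)(C)C)C1=O | intermediate
27 | TMSE 2α-(TBS-oxy)-10β-methyl-9-oxo-5α-decalin-19-oate | C1CC[C@@H]2[C@](C)(C[C@@H](O[Si](C)(C)C(C)(C)C)C[C@]2(C)C(=O)OCC[Si](C)(C)C)C1=O | intermediate
28 | potassium C8=C9 enolate of 27 | [K+].[O-]C1=CCC[C@@H]2[C@]1(C)C[C@@H](O[Si](C)(C)C(C)(C)C)C[C@]2(C)C(=O)OCC[Si](C)(C)C | intermediate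
29 | C9 enol triflate (C8=C9) of 27 | FC(F)(F)S(=O)(=O)OC1=CCC[C@@H]2[C@]1(C)C[C@@H](O[Si](C)(C)C(C)(C)C)C[C@]2(C)C(=O)OCC[Si](C)(C)C | intermediate
30 | 2-methyl-2-vinyl-1,3-dioxolane | C=CC1(C)OCCO1 | starting material
31 | 9-[2-(2-methyl-1,3-dioxolan-2-yl)ethyl]-9-borabicyclo[3.3.1]nonane | CC1(CCB2C3CCCC2CCC3)OCCO1 | intermediate
32 | Δ8(9)-ene with 9-[2-(2-methyl-1,3-dioxolan-2-yl)ethyl] chain (2α-OTBS, 19-TMSE ester) | CC1(CCC2=CCC[C@@H]3[C@]2(C)C[C@@H](O[Si](C)(C)C(C)(C)C)C[C@]3(C)C(=O)OCC[Si](C)(C)C)OCCO1 | intermediate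
33 | C8α-borane (9α-H) from 32 | B[C@@H]1CC[C@@H]2[C@](C)(C[C@@H](O[Si](C)(C)C(C)(C)C)C[C@]2(C)C(=O)OCC[Si](C)(C)C)[C@H]1CCC3(C)OCCO3 | intermediate
34 | 8α-hydroxy-9α-H compound (9β chain, C13 dioxolane) | O[C@@H]1CC[C@@H]2[C@](C)(C[C@@H](O[Si](C)(C)C(C)(C)C)C[C@]2(C)C(=O)OCC[Si](C)(C)C)[C@H]1CCC3(C)OCCO3 | intermediate
35 | 8-ketone (9β chain, C13 dioxolane) | O=C1CC[C@@H]2[C@](C)(C[C@@H](O[Si](C)(C)C(C)(C)C)C[C@]2(C)C(=O)OCC[Si](C)(C)C)[C@H]1CCC3(C)OCCO3 | intermediate
36 | 8(17)-ene with C13 dioxolane (2α-OTBS, 19-TMSE ester) | C=C1CC[C@@H]2[C@](C)(C[C@@H](O[Si](C)(C)C(C)(C)C)C[C@]2(C)C(=O)OCC[Si](C)(C)C)[C@H]1CCC3(C)OCCO3 | intermediate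
37 | TMSE 2α-(TBS-oxy)-13-oxo-14,15-dinorlabd-8(17)-en-19-oate | C=C1CC[C@@H]2[C@](C)(C[C@@H](O[Si](C)(C)C(C)(C)C)C[C@]2(C)C(=O)OCC[Si](C)(C)C)[C@H]1CCC(C)=O | intermediate
38 | 15-methyl 19-TMSE (13E)-2α-(TBS-oxy)labda-8(17),13-diene-15,19-dioate | C=C1CC[C@@H]2[C@](C)(C[C@@H](O[Si](C)(C)C(C)(C)C)C[C@]2(C)C(=O)OCC[Si](C)(C)C)[C@H]1CC/C(C)=C/C(=O)OC | intermediate
39 | (13E)-2α-hydroxy-15-methoxy-15-oxolabda-8(17),13-dien-19-oic acid | C=C1CC[C@@H]2[C@](C)(C[C@@H](O)C[C@]2(C)C(=O)O)[C@H]1CC/C(C)=C/C(=O)OC | intermediate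
40 | Hypoxyterpoid A, (13E)-2α-hydroxylabda-8(17),13-diene-15,19-dioic acid | C=C1CC[C@@H]2[C@](C)(C[C@@H](O)C[C@]2(C)C(=O)O)[C@H]1CC/C(C)=C/C(=O)O | target

**Step count.** Total: 26 steps. Longest linear sequence: 26 steps (from 1; all other building blocks are purchased).

**Steps most likely to fail**

Step 13. Methylene transfer may go astray in three ways: competing attack on C5=C6, ionisation of the doubly allylic carbinol by zinc iodide, or loss of the directing hydroxyl by lactonisation onto the syn C19 ester. The fallback sets out from 20 and returns at 21. The 2β-hydroxyl is acylated with bromoacetyl bromide/pyridine to the bromoacetate F1, which N,N′-ditosylhydrazine/DBU converts into the diazoacetate F2. Rh2(OAc)4 then delivers the tethered carbene to C1=C10 from the β face (intramolecular cyclopropanation of an allylic diazoacetate) to give the cyclopropane-fused γ-lactone F3. DIBAL at −78 °C gives the lactol F4, and Tsuji–Wilkinson decarbonylation of its open hydroxy-aldehyde form with RhCl(PPh3)3 removes the extra carbon with retention to give 21.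

Step 14. The alkenyl cyclopropane may be opened by hydrogenolysis, or hydrogen may be delivered from the β face (poor facial selectivity, possibly aided by hydroxyl binding to the metal). The fallback sets out from 21 and returns at 22. BH3·THF adds to C5=C6 from the α face (boron on C6, hydrogen on C5) to give the C6 borane F5, which alkaline peroxide oxidises to the 2β,6α-diol F6. The less hindered equatorial 6-hydroxyl is converted with thiocarbonyldiimidazole into the 6-O-(imidazol-1-ylthiocarbonyl) derivative F7. Bu3SnH/AIBN (Barton–McCombie deoxygenation) then gives 22; the C6 radical is not adjacent to the cyclopropane, so the ring should survive.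

Step 4. The two menthyl enol ethers differ only at a stereocentre remote from the auxiliary, so separation may be incomplete. The fallback sets out from 4 and returns at 14. Mono-hydrolysis of one enol ether (oxalic acid, wet THF) gives the racemic methyl vinylogous ester F8, and preparative chromatography on a chiral stationary phase gives the (S)-enantiomer F9. Steps 5 and 6 are then run unchanged: LDA gives the lithium enolate F10, alkylation with 8 gives the chloride F11, and addition of 12 gives the lithium alkoxide F12. Its acid hydrolysis releases methanol in place of menthol and gives 14.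

Further compounds
F1 | step 13 | 2β-bromoacetate of 20 | C1CC=C2C(=C[C@H](OC(=O)CBr)C[C@]2(C)C(=O)OCC[Si](C)(C)C)C13OCCO3
F2 | step 13 | 2β-diazoacetate of 20 | C1CC=C2C(=C[C@H](OC(=O)C=[N+]=[N-])C[C@]2(C)C(=O)OCC[Si](C)(C)C)C13OCCO3
F3 | step 13 | cyclopropane-fused γ-lactone (C20 carboxyl lactonised onto 2β-O) | C1CC=C2[C@@]3([C@H]4[C@@H]3[C@H](OC4=O)C[C@]2(C)C(=O)OCC[Si](C)(C)C)C15OCCO5
F4 | step 13 | corresponding lactol | C1CC=C2[C@@]3([C@H]4[C@@H]3[C@H](OC4O)C[C@]2(C)C(=O)OCC[Si](C)(C)C)C15OCCO5
F5 | step 14 | C6α-borane with 5α-H from 21 (shown with free 2β-OH) | C1C[C@H](B)[C@@H]2[C@@]3(C[C@@H]3[C@H](O)C[C@]2(C)C(=O)OCC[Si](C)(C)C)C14OCCO4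
F6 | step 14 | 2β,6α-diol with 5α-H | C1C[C@H](O)[C@@H]2[C@@]3(C[C@@H]3[C@H](O)C[C@]2(C)C(=O)OCC[Si](C)(C)C)C14OCCO4
F7 | step 14 | 6-O-(imidazol-1-ylthiocarbonyl) derivative of the diol | C1C[C@H](OC(=S)n5ccnc5)[C@@H]2[C@@]3(C[C@@H]3[C@H](O)C[C@]2(C)C(=O)OCC[Si](C)(C)C)C14OCCO4
F8 | step 4 | racemic TMSE 3-methoxy-1-methyl-5-oxocyclohex-3-ene-1-carboxylate | O=C1C=C(OC)CC(C)(C(=O)OCC[Si](C)(C)C)C1
F9 | step 4 | TMSE (1S)-3-methoxy-1-methyl-5-oxocyclohex-3-ene-1-carboxylate | O=C1C=C(OC)C[C@](C)(C(=O)OCC[Si](C)(C)C)C1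
F10 | step 4 | lithium α′-enolate of the (S)-methyl vinylogous ester | [Li+].[O-]C1=C[C@@](C)(C(=O)OCC[Si](C)(C)C)CC(OC)=C1
F11 | step 4 | TMSE (1S)-6-(3-chloropropyl)-3-methoxy-1-methyl-5-oxocyclohex-3-ene-1-carboxylate (C5 epimers) | ClCCCC1C(=O)C=C(OC)C[C@]1(C)C(=O)OCC[Si](C)(C)C
F12 | step 4 | lithium alkoxide of the dithiane 1,2-adduct of the chloride | [Li+].[O-]C1(C2SCCCS2)C=C(OC)C[C@](C)(C(=O)OCC[Si](C)(C)C)C1CCCCl
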